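**Assumption:** commercial natural (R)-rosmarinic acid and (E)-p-coumaric acid are the starting materials; ring numbering is C1 = CO2H carbon, C2 = 4-hydroxyphenyl carbon, C3 = ester carbon, C4 = catechol carbon, which makes the target (1R,2R,3S,4S) with an (R) side chain.

## Retrosynthetic overview

1. The target is the all-trans, head-to-tail [2+2] heterodimer of the caffeoyl C=C of (R)-rosmarinic acid and the C=C of p-coumaric acid (carboxyl carbons cis-1,3, aryl groups cis-1,3, every vicinal pair trans).
2. Disconnect C2–C3 and C1–C4 by a photochemical [2+2], made intramolecular by joining the two free CO2H groups as a methylene diester (acylal).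
3. The (R)-danshensu centre, bought in rosmarinic acid, sits in that tether and is the only source of chirality for the four ring centres.
4. Ring order: acylal tether (two steps), then cyclobutane and 11-membered bridge together in the photochemical step, then hydrolytic loss of the CH2 link as formaldehyde.

## Route

Step 1
Reactants: 1 (E)-p-coumaric acid
Product: 2 chloromethyl (2E)-3-(4-hydroxyphenyl)prop-2-enoate
Conditions: ClCH2I (8 equiv), KHCO3 (1.05 equiv), DMF, rt, dark
Reagents that add atoms: chloroiodomethane (ClCI)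
Why: Bicarbonate deprotonates only the carboxylic acid, and the carboxylate displaces iodide from excess ClCH2I (SN2 O-alkylation, chloromethyl ester synthesis) while the neutral phenol is untouched; no stereocentre is formed.

Step 2
Reactants: 2 chloromethyl p-coumarate; 3 (R)-rosmarinic acid
Product: 4 mixed methylene diester (acylal) of 1 and 3
Conditions: KHCO3 (1.0 equiv), NaI (10 mol %), DMF, rt, Ar, dark
Reagents that add atoms: none
Why: One equivalent of base ionises only the α-acyloxy carboxylic acid of 3 (pKa ≈ 3), which alkylates on oxygen with the in situ iodomethyl ester (Finkelstein-assisted SN2, acyloxymethyl ester synthesis); the five phenolic OH groups stay neutral and the (R) centre is not touched.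

Step 3
Reactants: 4 mixed methylene diester
Product: 5 methylene-bridged macrocyclic cyclobutane (all-trans ring, carboxyl carbons cis-1,3 in an 11-membered bridge)
Conditions: fac-Ir(dFppy)3 (2 mol %), degassed DMF (2 mM), 405 nm LEDs, rt
Reagents that add atoms: none
Why: Proposed new method: a triplet-sensitised, register-shifted, macrocyclising head-to-tail [2+2] across an unsymmetrical acylal tether, with face selection relayed from the (R) ester centre (closest known reactions: sensitised intramolecular [2+2] of diol-tethered dicinnamates, which hold both acyl groups in register and give head-to-head truxinates, and crossed [2+2] photocycloadditions of 1,5-dienes). Energy transfer gives a cinnamoyl triplet; the caffeoyl unit hangs on the stereocentre through one atom (O) but the coumaroyl unit through four (C(=O)–O–CH2–O) that must fold back past that centre, so only the coumaroyl Cβ can reach the caffeoyl alkene and the carbon it meets is Cα′, making the first bond the head-to-tail C2–C3 bond (11-membered ring; the head-to-head Cα–Cα′ contact is out of reach and would need a more strained 10-membered ring). In the preferred conformer of the secondary ester (C–H eclipsing C=O, Z-ester, s-cis enoate) the carboxylate arm of the (R) centre lies on the Si face of the caffeoyl alkene and the benzyl group on the Re face, so delivery from the arm sets C3 as S. The resulting 1,4-diradical (coumaroyl Cα, benzylic caffeoyl Cβ′) closes C1–C4 after spin inversion with both aryl groups trans to their neighbours while the short bridge forces the two carboxyl carbons cis-1,3, giving the (1R,2S,3S,4R) ring; E/Z scrambling of 4 does not matter because both isomers give the same twisted triplet.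

Step 4
Reactants: 5 methylene-bridged macrocyclic cyclobutane
Product: 7 CNP0270917.1 (target), via hydroxymethyl ester 6 (not isolated)
Conditions: K2CO3 (aq, pH ≈ 10), THF–H2O, 0 °C, Ar; then 1 M HCl
Reagents that add atoms: water (O)
Why: The acylal is an activated ester, so hydroxide attacks its α-acyloxy-substituted carbonyl and the resulting hydroxymethyl ester (a hemiacetal ester) loses formaldehyde spontaneously (acylal hydrolysis), while the hindered secondary cyclobutanecarboxylate ester is much slower and the ring centres, already all-trans, are not scrambled.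

## Compound list

1 | (2E)-3-(4-hydroxyphenyl)prop-2-enoic acid (p-coumaric acid) | OC(=O)/C=C/c1ccc(O)cc1 | starting material
2 | chloromethyl (2E)-3-(4-hydroxyphenyl)prop-2-enoate | ClCOC(=O)/C=C/c1ccc(O)cc1 | intermediate
3 | (R)-rosmarinic acid, (2R)-2-{[(2E)-3-(3,4-dihydroxyphenyl)prop-2-enoyl]oxy}-3-(3,4-dihydroxyphenyl)propanoic acid | OC(=O)[C@@H](Cc1ccc(O)c(O)c1)OC(=O)/C=C/c1ccc(O)c(O)c1 | starting material
4 | {[(2E)-3-(4-hydroxyphenyl)prop-2-enoyl]oxy}methyl (2R)-2-{[(2E)-3-(3,4-dihydroxyphenyl)prop-2-enoyl]oxy}-3-(3,4-dihydroxyphenyl)propanoate | O=C(/C=C/c1ccc(O)cc1)OCOC(=O)[C@@H](Cc1ccc(O)c(O)c1)OC(=O)/C=C/c1ccc(O)c(O)c1 | intermediate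
5 | macrocycle: compound 7 with the oxygen of its C1 carboxyl and the oxygen of its side-chain carboxyl joined by one CH2 (11-membered 1,3-bridge on the cyclobutane; ring centres as in 7, side-chain centre R) | O=C(OC3)[C@@H]1[C@@H](c2ccc(O)cc2)[C@H](C(=O)O[C@H](Cc2ccc(O)c(O)c2)C(=O)O3)[C@H]1c1ccc(O)c(O)c1 | intermediate
6 | compound 7 with its C1 carboxyl as the hydroxymethyl ester (HOCH2O–C(=O)–) | O=C(OCO)[C@@H]1[C@@H](c2ccc(O)cc2)[C@H](C(=O)O[C@H](Cc2ccc(O)c(O)c2)C(=O)O)[C@H]1c1ccc(O)c(O)c1 | intermediate
7 | (1R,2R,3S,4S)-3-{[(1R)-1-carboxy-2-(3,4-dihydroxyphenyl)ethoxy]carbonyl}-4-(3,4-dihydroxyphenyl)-2-(4-hydroxyphenyl)cyclobutane-1-carboxylic acid | O=C(O)[C@@H]1[C@@H](c2ccc(O)cc2)[C@H](C(=O)O[C@H](Cc2ccc(O)c(O)c2)C(=O)O)[C@H]1c1ccc(O)c(O)c1 | target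

## Step count and risks

Total steps: 4. Longest linear sequence: 4 (1 → 2 → 4 → 5 → 7).

**Step 3 (proposed new step, the most likely to fail).** The regiochemical and facial arguments rest on a conformational model, not on a precedent. Possible outcomes are head-to-head (truxinate-type) closure as with in-register tethers, no cycloaddition beyond E/Z isomerisation, or a poor ratio of 5 to its ring-enantiomeric diastereomer (which would need RP-HPLC). The fallback uses known chemistry only, sets out from 3 and comes back at 7. It takes the regiochemistry from the rule of five instead of the tether, and it gives up control of the ring configuration, which is then resolved by separating diastereomers.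

Saponification of 3 (aq NaOH, N2, then acid) gives (R)-danshensu F1. Benzyl bromide and K2CO3 in DMF convert it into benzyl (2R)-3-[3,4-bis(benzyloxy)phenyl]-2-hydroxypropanoate F2. Separately, butane-2,3-dione is condensed with 4-(benzyloxy)benzaldehyde (piperidinium acetate) to (4E)-5-[4-(benzyloxy)phenyl]pent-4-ene-2,3-dione F3, and then with 3,4-bis(benzyloxy)benzaldehyde to (1E,5E)-1-[4-(benzyloxy)phenyl]-6-[3,4-bis(benzyloxy)phenyl]hexa-1,5-diene-3,4-dione F4.

Irradiation of dilute F4 with visible light gives, by the established crossed [2+2] of hexa-1,5-diene-3,4-diones, the meso 5,6-diarylbicyclo[2.1.1]hexane-2,3-dione F5 with both aryl groups anti to the dione bridge. Baeyer–Villiger oxidation of the α-diketone (mCPBA) gives the all-trans 6,7-diaryl-3-oxabicyclo[3.1.1]heptane-2,4-dione F6. DMAP-mediated opening of F6 with F2 gives the hexabenzyl-protected target F7 together with its ring-enantiomeric diastereomer F8 (about 1:1, since the two carbonyls differ only in a remote aryl substituent; separated by HPLC). Hydrogenolysis of F7 (H2, Pd/C) gives 7.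

**Step 2.** The risk is competing O-alkylation of the catechols of 3, or of the phenol of 2, by the halomethyl ester. The fallback sets out from 3 and comes back at 4, masking the catechols in situ. Compound 3 with phenylboronic acid (2 equiv, 4 Å sieves) gives rosmarinic acid bis(phenylboronate) F9. Alkylation with 2 (iPr2NEt, NaI, MeCN) gives the bis(phenylboronate) of the acylal F10. Aqueous work-up with mannitol releases 4.

**Step 4.** The risk is competing cleavage of the caffeoyl-derived secondary ester, or base and air damage to the catecholates in the presence of the liberated formaldehyde. The fallback sets out from 5 and comes back at 7, replacing acyl–oxygen hydrolysis by alkyl–oxygen cleavage. Iodotrimethylsilane (from TMSCl/NaI, MeCN, 0 °C) silylates the phenols and dealkylates the acylal at its CH2 by SN2, giving the heptakis(trimethylsilyl) derivative of 7 F11. Work-up with aqueous methanol gives 7.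

## Further compounds

F1 | step 3 | (R)-danshensu, (2R)-3-(3,4-dihydroxyphenyl)-2-hydroxypropanoic acid | O[C@H](Cc1ccc(O)c(O)c1)C(=O)O
F2 | step 3 | benzyl (2R)-3-[3,4-bis(benzyloxy)phenyl]-2-hydroxypropanoate | O[C@H](Cc1ccc(OCc2ccccc2)c(OCc2ccccc2)c1)C(=O)OCc1ccccc1
F3 | step 3 | (4E)-5-[4-(benzyloxy)phenyl]pent-4-ene-2,3-dione | CC(=O)C(=O)/C=C/c1ccc(OCc2ccccc2)cc1
F4 | step 3 | (1E,5E)-1-[4-(benzyloxy)phenyl]-6-[3,4-bis(benzyloxy)phenyl]hexa-1,5-diene-3,4-dione | O=C(/C=C/c1ccc(OCc2ccccc2)cc1)C(=O)/C=C/c1ccc(OCc2ccccc2)c(OCc2ccccc2)c1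
F5 | step 3 | 5-[4-(benzyloxy)phenyl]-6-[3,4-bis(benzyloxy)phenyl]bicyclo[2.1.1]hexane-2,3-dione, both aryl groups anti to the C2–C3 bridge (meso) | O=C3[C@@H]1[C@@H](c2ccc(OCc4ccccc4)cc2)[C@H](C3=O)[C@H]1c1ccc(OCc2ccccc2)c(OCc2ccccc2)c1
F6 | step 3 | 6-[4-(benzyloxy)phenyl]-7-[3,4-bis(benzyloxy)phenyl]-3-oxabicyclo[3.1.1]heptane-2,4-dione, both aryl groups anti to the anhydride bridge (meso) | O=C3[C@@H]1[C@@H](c2ccc(OCc4ccccc4)cc2)[C@H](C(=O)O3)[C@H]1c1ccc(OCc2ccccc2)c(OCc2ccccc2)c1
F7 | step 3 | hexabenzyl-protected 7 (five O-benzyl ethers, side-chain benzyl ester, free C1 carboxylic acid; configuration as in 7) | O=C(O)[C@@H]1[C@@H](c2ccc(OCc3ccccc3)cc2)[C@H](C(=O)O[C@H](Cc2ccc(OCc3ccccc3)c(OCc3ccccc3)c2)C(=O)OCc2ccccc2)[C@H]1c1ccc(OCc2ccccc2)c(OCc2ccccc2)c1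
F8 | step 3 | diastereomer of F7 with the mirror-image cyclobutane (side chain on the other carboxyl of the meso anhydride), removed by HPLC | O=C(O[C@H](Cc2ccc(OCc3ccccc3)c(OCc3ccccc3)c2)C(=O)OCc2ccccc2)[C@@H]1[C@@H](c2ccc(OCc3ccccc3)cc2)[C@H](C(=O)O)[C@H]1c1ccc(OCc2ccccc2)c(OCc2ccccc2)c1
F9 | step 2 | (R)-rosmarinic acid bis(phenylboronate) (both catechols as 2-phenyl-1,3,2-benzodioxaboroles) | OC(=O)[C@@H](Cc1ccc2OB(c3ccccc3)Oc2c1)OC(=O)/C=C/c1ccc2OB(c3ccccc3)Oc2c1
F10 | step 2 | bis(phenylboronate) of 4 | O=C(/C=C/c1ccc(O)cc1)OCOC(=O)[C@@H](Cc1ccc2OB(c3ccccc3)Oc2c1)OC(=O)/C=C/c1ccc2OB(c3ccccc3)Oc2c1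
F11 | step 4 | heptakis(trimethylsilyl) derivative of 7 (five aryl TMS ethers, two TMS esters) | C[Si](C)(C)OC(=O)[C@@H]1[C@@H](c2ccc(O[Si](C)(C)C)cc2)[C@H](C(=O)O[C@H](Cc2ccc(O[Si](C)(C)C)c(O[Si](C)(C)C)c2)C(=O)O[Si](C)(C)C)[C@H]1c1ccc(O[Si](C)(C)C)c(O[Si](C)(C)C)c1
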